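Ring B of the cis-decalin (C5–C10, eremophilane numbering) is disconnected by a retro-[4+2]. One thermal intramolecular Diels–Alder reaction forms C6–C7 and C5–C10 together and closes both carbocycles: the 2-silyloxydiene C7=C8(OTBS)–C9=C10 of an acyclic tetraene adds to the C5 isopropenyl group held by the C1–C4 tether. The step exploits the C8 ketone/C9 acyloxy pair of ring B, which maps onto the regiodefined C8=C9 silyl enol ether it delivers; Rubottom oxidation then gives the 9β-hydroxy-8-ketone. The C3/C4 centres, set from a Sharpless epoxide, steer C5 and C10; C7 is finally equilibrated to its equatorial configuration.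

Key step: step 10

Remark: eremophilane numbering is used for positions (C1–C10 decalin, C15 on C4, C14 on C5, C11–C13 isopropenyl on C7); β is the face of the C5 methyl group. The target is then 3α,9β-bis(senecioyloxy)-10βH-eremophil-11-en-8-one with 7β-isopropenyl, (3R,4R,5R,7R,9R,10S).
Remark: dimethyldioxirane is taken as a freshly prepared acetone solution; all numbered starting materials are assumed commercial.

Step 1
Reactants: 1 (E)-but-2-en-1-ol
Product: 2 (2R,3R)-2,3-epoxybutan-1-ol
Conditions: Ti(OiPr)4 (cat.), D-(−)-DIPT, t-BuOOH, 4 Å MS, CH2Cl2, −20 °C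
Reagents that add atoms: tert-butyl hydroperoxide, CC(C)(C)OO
Why: Sharpless asymmetric epoxidation, in which the D-(−)-tartrate directs oxygen to the face of the (E)-allylic alcohol that gives the (2R,3R)-epoxide, fixing the future C3–O centre and, after inversion in step 2, C4.

Step 2
Reactants: 2 (2R,3R)-2,3-epoxybutan-1-ol; 3 isopropenylmagnesium bromide
Product: 4 (2S,3R)-3,4-dimethylpent-4-ene-1,2-diol
Conditions: 3 (3 equiv), CuI (10 mol%), THF, −30 → −10 °C; aq. NH4Cl
Reagents that add atoms: isopropenylmagnesium bromide, C=C(C)[Mg]Br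
Why: Copper-catalysed Grignard opening of a 2,3-epoxy alcohol, which takes place at C3 with SN2 inversion, so the methyl-bearing carbon becomes (R) while the carbinol carbon keeps the epoxide configuration (the syn C3–O/C4–Me pattern of the target).

Step 3
Reactants: 4 (2S,3R)-3,4-dimethylpent-4-ene-1,2-diol
Product: 5 (2S,3R)-2-hydroxy-3,4-dimethylpent-4-en-1-yl 4-methylbenzenesulfonate
Conditions: TsCl (1.05 equiv), Bu2SnO (cat.), Et3N, CH2Cl2, 0 °C
Reagents that add atoms: 4-toluenesulfonyl chloride, Cc1ccc(cc1)S(Cl)(=O)=O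
Why: Tin-acetal-catalysed selective sulfonylation of the primary hydroxyl of a 1,2-diol; no stereocentre is touched.

Step 4
Reactants: 5 (2S,3R)-2-hydroxy-3,4-dimethylpent-4-en-1-yl 4-methylbenzenesulfonate; 6 acetonitrile
Product: 8 (4R,5R)-4-hydroxy-5,6-dimethylhept-6-enenitrile, via terminal epoxide 7 (not isolated)
Conditions: NaH, THF, 0 °C; then LiCH2CN (from 6 and n-BuLi, THF, −78 °C), −78 °C → rt; aq. NH4Cl
Reagents that add atoms: acetonitrile, CC#N
Why: Intramolecular Williamson closure to the terminal epoxide (retention at the carbinol carbon) followed by SN2 opening at the unhindered CH2 by lithioacetonitrile, which adds C1 and C10 without touching a stereocentre.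

Step 5
Reactants: 8 (4R,5R)-4-hydroxy-5,6-dimethylhept-6-enenitrile
Product: 9 (4R,5R)-5,6-dimethyl-4-(triethylsilyloxy)hept-6-enenitrile
Conditions: TESCl, imidazole, DMF, 0 °C → rt
Reagents that add atoms: chlorotriethylsilane, CC[Si](Cl)(CC)CC
Why: Standard silylation of a secondary alcohol; the TES ether survives the hydride, Grignard, amide-base and thermal steps and is removed together with the enol silane in step 11.

Step 6
Reactants: 9 (4R,5R)-5,6-dimethyl-4-(triethylsilyloxy)hept-6-enenitrile
Product: 10 (4R,5R)-5,6-dimethyl-4-(triethylsilyloxy)hept-6-enal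
Conditions: DIBAL-H (1.2 equiv), CH2Cl2, −78 °C; then aq. Rochelle salt
Reagents that add atoms: water, O
Why: Partial reduction of the nitrile to the N-aluminio imine, which is hydrolysed to the aldehyde on work-up; the alkene and silyl ether are inert.

Step 7
Reactants: 10 (4R,5R)-5,6-dimethyl-4-(triethylsilyloxy)hept-6-enal; 11 diethyl {2-[methoxy(methyl)amino]-2-oxoethyl}phosphonate
Product: 12 (2E,6R,7R)-N-methoxy-N,7,8-trimethyl-6-(triethylsilyloxy)nona-2,8-dienamide
Conditions: 11, NaH, THF, 0 °C → rt
Reagents that add atoms: diethyl {2-[methoxy(methyl)amino]-2-oxoethyl}phosphonate, CCOP(=O)(CC(=O)N(C)OC)OCC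
Why: Horner–Wadsworth–Emmons olefination with a stabilised phosphonate, which gives the (E)-C9=C10 alkene required for the cycloaddition geometry.

Step 8
Reactants: 12 (2E,6R,7R)-N-methoxy-N,7,8-trimethyl-6-(triethylsilyloxy)nona-2,8-dienamide; 13 2-methylallylmagnesium chloride
Product: 14 (5E,9R,10R)-2,10,11-trimethyl-9-(triethylsilyloxy)dodeca-1,5,11-trien-4-one
Conditions: 13 (1.3 equiv), THF, −78 °C; cold aq. NH4Cl
Reagents that add atoms: 2-methylallylmagnesium chloride, C=C(C)C[Mg]Cl
Why: Weinreb ketone synthesis, in which the chelated tetrahedral intermediate prevents over-addition and releases the β,γ-unsaturated enone only on cold neutral work-up, so the doubly activated C7H2 is not isomerised.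

Step 9
Reactants: 14 (5E,9R,10R)-2,10,11-trimethyl-9-(triethylsilyloxy)dodeca-1,5,11-trien-4-one
Product: 15 (3Z,5E,9R,10R)-4-(tert-butyldimethylsilyloxy)-2,10,11-trimethyl-9-(triethylsilyloxy)dodeca-1,3,5,11-tetraene
Conditions: LiHMDS, TBSCl, THF–DMPU, −78 °C
Reagents that add atoms: tert-butyldimethylsilyl chloride, CC(C)(C)[Si](C)(C)Cl
Why: Kinetic α′-deprotonation at the doubly activated C7H2 and O-silylation give the cross-conjugated 2-silyloxydiene, the (3Z)-enol ether (isopropenyl cis to OSi) being expected because the isopropenyl group avoids the 1,3-clash with the C9 vinyl residue.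

Step 10
Reactants: 15 (3Z,5E,9R,10R)-4-(tert-butyldimethylsilyloxy)-2,10,11-trimethyl-9-(triethylsilyloxy)dodeca-1,3,5,11-tetraene
Product: 16 8-(tert-butyldimethylsilyloxy)-3α-(triethylsilyloxy)-7βH,10βH-eremophila-8,11-diene (cis-fused; 4β,5β-dimethyl; 7α-isopropenyl)
Conditions: PhMe (0.01 M), BHT (cat.), silylated sealed tube, 175 °C
Reagents that add atoms: none
Why: Thermal, concerted but asynchronous [4π+2π] cycloaddition (type-1 intramolecular Diels–Alder reaction of a 1,7,9-decatriene) in which the electron-rich 2-silyloxydiene C7=C8–C9=C10 adds suprafacially across the unactivated C5=C6 isopropenyl group, the closest known reaction type being the thermal cyclisation of 2-silyloxy trienes onto tethered 1,1-disubstituted alkenes. Ring B (C5–C6–C7–C8–C9–C10) closes in the [4+2] mode through a boat-like array, and ring A (C10–C1–C2–C3–C4–C5) closes as the chair-like four-carbon tether when C5 bonds to C10. C5 is controlled by C3/C4: with OTES and the C4 methyl equatorial and C4–H eclipsing C5=C6 (A1,3 strain), the C5 methyl is axial and cis to the C4 methyl. C10 follows from the endo-tether (cis-fused) transition state, expected to be preferred because bonding at the nascent quaternary C5 lags behind C6–C7 bonding (the situation known to favour cis fusion) and because the exo-tether alternative places the C5 methyl under the diene. C7 follows from the (3Z)-enol ether: the outside isopropenyl group ends cis to C1 (7α) and is corrected in step 13. The step needs endo- over exo-tether selectivity and an intact diene; the (E)-C9=C10 bond rules out [1,5]-H shifts, and high dilution, BHT and a base-washed tube suppress oligomerisation and enol ether hydrolysis.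

Step 11
Reactants: 16 8-(tert-butyldimethylsilyloxy)-3α-(triethylsilyloxy)-7βH,10βH-eremophila-8,11-diene
Product: 19 3α,9β-dihydroxy-7βH,10βH-eremophil-11-en-8-one, via silyloxy epoxide 17 (not isolated), via TES-protected ketol 18 (not isolated)
Conditions: DMDO (1.05 equiv, acetone), CH2Cl2, −78 → −40 °C; then HF·pyridine, THF–pyridine, 0 °C → rt
Reagents that add atoms: dimethyldioxirane, CC1(C)OO1
Why: Rubottom oxidation, in which the electron-rich silyl enol ether is epoxidised ahead of the two 1,1-disubstituted alkenes and from the β-face (the α-face is blocked by the axial C4–C5 bond and the 7α-isopropenyl group), and fluoride then opens the silyloxy epoxide to the 9β-hydroxy-8-ketone and removes the TES ether.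

Step 12
Reactants: 19 3α,9β-dihydroxy-7βH,10βH-eremophil-11-en-8-one; 20 3-methylbut-2-enoyl chloride
Product: 21 3α,9β-bis(3-methylbut-2-enoyloxy)-7βH,10βH-eremophil-11-en-8-one (7-epimer of the target)
Conditions: 20 (4 equiv), pyridine, DMAP (cat.), CH2Cl2, 0 °C → rt
Reagents that add atoms: 3-methylbut-2-enoyl chloride, CC(C)=CC(Cl)=O
Why: DMAP-catalysed acylation of both secondary hydroxyls with pyridine as the only base, which avoids ketene-mediated deconjugation of the senecioyl group and touches no stereocentre.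

Step 13
Reactants: 21 3α,9β-bis(3-methylbut-2-enoyloxy)-7βH,10βH-eremophil-11-en-8-one
Product: 22 3α,9β-bis(3-methylbut-2-enoyloxy)-7αH,10βH-eremophil-11-en-8-one, (3R,4R,5R,7R,9R,10S), the target
Conditions: DBU (0.2 equiv), PhMe, rt, monitored; AcOH quench
Reagents that add atoms: none
Why: Base-mediated epimerisation under thermodynamic control via the C7 enolate moves the axial 7α-isopropenyl group (syn to the axial C4–C5 bond) to the equatorial 7β position while C9 already carries its ester equatorially, and because α-reprotonation is faster than γ-reprotonation the equilibration is stopped before the C11 double bond moves into conjugation.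

Compound list
1 | (E)-but-2-en-1-ol | C/C=C/CO | starting material
2 | (2R,3R)-2,3-epoxybutan-1-ol | OC[C@H]1O[C@@H]1C | intermediate
3 | isopropenylmagnesium bromide | C=C(C)[Mg]Br | starting material
4 | (2S,3R)-3,4-dimethylpent-4-ene-1,2-diol | OC[C@@H](O)[C@H](C)C(C)=C | intermediate
5 | (2S,3R)-2-hydroxy-3,4-dimethylpent-4-en-1-yl 4-methylbenzenesulfonate | Cc1ccc(cc1)S(=O)(=O)OC[C@@H](O)[C@H](C)C(C)=C | intermediate
6 | acetonitrile | CC#N | starting material
7 | (2S)-2-[(2R)-3-methylbut-3-en-2-yl]oxirane (not isolated) | C1O[C@H]1[C@H](C)C(C)=C | intermediate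
8 | (4R,5R)-4-hydroxy-5,6-dimethylhept-6-enenitrile | N#CCC[C@@H](O)[C@H](C)C(C)=C | intermediate
9 | (4R,5R)-5,6-dimethyl-4-(triethylsilyloxy)hept-6-enenitrile | N#CCC[C@@H](O[Si](CC)(CC)CC)[C@H](C)C(C)=C | intermediate
10 | (4R,5R)-5,6-dimethyl-4-(triethylsilyloxy)hept-6-enal | O=CCC[C@@H](O[Si](CC)(CC)CC)[C@H](C)C(C)=C | intermediate
11 | diethyl {2-[methoxy(methyl)amino]-2-oxoethyl}phosphonate | CCOP(=O)(CC(=O)N(C)OC)OCC | starting material
12 | (2E,6R,7R)-N-methoxy-N,7,8-trimethyl-6-(triethylsilyloxy)nona-2,8-dienamide | CON(C)C(=O)/C=C/CC[C@@H](O[Si](CC)(CC)CC)[C@H](C)C(C)=C | intermediate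
13 | 2-methylallylmagnesium chloride | C=C(C)C[Mg]Cl | starting material
14 | (5E,9R,10R)-2,10,11-trimethyl-9-(triethylsilyloxy)dodeca-1,5,11-trien-4-one | C=C(C)CC(=O)/C=C/CC[C@@H](O[Si](CC)(CC)CC)[C@H](C)C(C)=C | intermediate
15 | (3Z,5E,9R,10R)-4-(tert-butyldimethylsilyloxy)-2,10,11-trimethyl-9-(triethylsilyloxy)dodeca-1,3,5,11-tetraene | C=C(C)/C=C(\O[Si](C)(C)C(C)(C)C)/C=C/CC[C@@H](O[Si](CC)(CC)CC)[C@H](C)C(C)=C | intermediate
16 | 8-(tert-butyldimethylsilyloxy)-3α-(triethylsilyloxy)-7βH,10βH-eremophila-8,11-diene (cis-fused, 7α-isopropenyl) | C=C(C)[C@@H]1C[C@@]2(C)[C@H](CC[C@@H](O[Si](CC)(CC)CC)[C@@H]2C)C=C1O[Si](C)(C)C(C)(C)C | intermediate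
17 | 8β,9β-epoxide of 16 (silyloxy epoxide, not isolated) | C=C(C)[C@@H]1C[C@@]2(C)[C@H](CC[C@@H](O[Si](CC)(CC)CC)[C@@H]2C)[C@H]3O[C@@]13O[Si](C)(C)C(C)(C)C | intermediate
18 | 9β-hydroxy-3α-(triethylsilyloxy)-7βH,10βH-eremophil-11-en-8-one (not isolated) | C=C(C)[C@@H]1C[C@@]2(C)[C@H](CC[C@@H](O[Si](CC)(CC)CC)[C@@H]2C)[C@@H](O)C1=O | intermediate
19 | 3α,9β-dihydroxy-7βH,10βH-eremophil-11-en-8-one | C=C(C)[C@@H]1C[C@@]2(C)[C@H](CC[C@@H](O)[C@@H]2C)[C@@H](O)C1=O | intermediate
20 | 3-methylbut-2-enoyl chloride (senecioyl chloride) | CC(C)=CC(Cl)=O | starting material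
21 | 3α,9β-bis(3-methylbut-2-enoyloxy)-7βH,10βH-eremophil-11-en-8-one (7-epi-target) | C=C(C)[C@@H]1C[C@@]2(C)[C@H](CC[C@@H](OC(=O)C=C(C)C)[C@@H]2C)[C@@H](OC(=O)C=C(C)C)C1=O | intermediate
22 | 3α,9β-bis(3-methylbut-2-enoyloxy)-7αH,10βH-eremophil-11-en-8-one (CNP0264508.1) | C=C(C)[C@H]1C[C@@]2(C)[C@H](CC[C@@H](OC(=O)C=C(C)C)[C@@H]2C)[C@@H](OC(=O)C=C(C)C)C1=O | target

Total step count: 13. Longest linear sequence: 13 steps (1 → 22).

Steps most likely to fail

Step 10. The endo-tether and exo-tether transition states may not be well differentiated, so that much trans-fused (10α-H) material forms. The fallback sets out from 15 and rejoins at 22; it sets the ring fusion by reagent control instead of in the cycloaddition. The thermolysis is run as before and the trans-fused adduct 8-(tert-butyldimethylsilyloxy)-3α-(triethylsilyloxy)-7αH,10αH-eremophila-8,11-diene F1 (it carries 7β-isopropenyl) is separated. Saegusa–Ito oxidation (Pd(OAc)2, MeCN) erases C10 and gives 3α-(triethylsilyloxy)-7αH-eremophila-9,11-dien-8-one F2. Conjugate reduction with Stryker's reagent and trapping of the copper enolate with TBSOTf should deliver hydride to the β-face of C10, as in the cis-selective reductions of angular-methyl octalones, giving the cis-fused 8-(tert-butyldimethylsilyloxy)-3α-(triethylsilyloxy)-7αH,10βH-eremophila-8,11-diene F3. The conditions of step 11 convert F3, via its 8β,9β-silyloxy epoxide F4 and 9β-hydroxy-3α-(triethylsilyloxy)-7αH,10βH-eremophil-11-en-8-one F5, into 3α,9β-dihydroxy-7αH,10βH-eremophil-11-en-8-one F6. The conditions of step 12 then give 22 directly, without the final epimerisation.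

Step 13. During base equilibration of 21 the C11 double bond may migrate into conjugation with the ketone, or the senecioates may be damaged. The fallback sets out from 16 and rejoins at 22; it moves the equilibration to a fully silyl-protected ketone that carries neither enoate esters nor a free ketol. Buffered mCPBA (NaHCO3, CH2Cl2) oxidises 16 through 17 with silyl migration to 9β-(tert-butyldimethylsilyloxy)-3α-(triethylsilyloxy)-7βH,10βH-eremophil-11-en-8-one F7. Equilibration of C7 on this compound (K2CO3, MeOH or catalytic DBU) gives the 7β-isopropenyl epimer 9β-(tert-butyldimethylsilyloxy)-3α-(triethylsilyloxy)-7αH,10βH-eremophil-11-en-8-one F8. HF·pyridine then gives the diol F6, and the conditions of step 12 give 22.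

Step 11. The dioxirane may also oxidise the two 1,1-disubstituted alkenes, or the labile silyloxy epoxide may decompose. The fallback sets out from 16 and rejoins at 18; it replaces epoxidation by an O-selective nitroso aldol reaction. Nitrosobenzene with catalytic TESOTf (CH2Cl2, −78 °C), which does not touch unactivated alkenes, gives 9β-(N-phenylaminooxy)-3α-(triethylsilyloxy)-7βH,10βH-eremophil-11-en-8-one F9. N–O cleavage (CuSO4, MeOH) gives 18, which HF·pyridine converts into 19 as in step 11.

Further compounds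
F1 | step 10 | 8-(tert-butyldimethylsilyloxy)-3α-(triethylsilyloxy)-7αH,10αH-eremophila-8,11-diene (trans-fused adduct) | C=C(C)[C@H]1C[C@@]2(C)[C@@H](CC[C@@H](O[Si](CC)(CC)CC)[C@@H]2C)C=C1O[Si](C)(C)C(C)(C)C
F2 | step 10 | 3α-(triethylsilyloxy)-7αH-eremophila-9,11-dien-8-one | C=C(C)[C@H]1C[C@@]2(C)C(CC[C@@H](O[Si](CC)(CC)CC)[C@@H]2C)=CC1=O
F3 | step 10 | 8-(tert-butyldimethylsilyloxy)-3α-(triethylsilyloxy)-7αH,10βH-eremophila-8,11-diene (cis-fused, 7β-isopropenyl) | C=C(C)[C@H]1C[C@@]2(C)[C@H](CC[C@@H](O[Si](CC)(CC)CC)[C@@H]2C)C=C1O[Si](C)(C)C(C)(C)C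
F4 | step 10 | 8β,9β-epoxide of F3 | C=C(C)[C@H]1C[C@@]2(C)[C@H](CC[C@@H](O[Si](CC)(CC)CC)[C@@H]2C)[C@H]3O[C@@]13O[Si](C)(C)C(C)(C)C
F5 | step 10 | 9β-hydroxy-3α-(triethylsilyloxy)-7αH,10βH-eremophil-11-en-8-one | C=C(C)[C@H]1C[C@@]2(C)[C@H](CC[C@@H](O[Si](CC)(CC)CC)[C@@H]2C)[C@@H](O)C1=O
F6 | step 10 | 3α,9β-dihydroxy-7αH,10βH-eremophil-11-en-8-one | C=C(C)[C@H]1C[C@@]2(C)[C@H](CC[C@@H](O)[C@@H]2C)[C@@H](O)C1=O
F7 | step 13 | 9β-(tert-butyldimethylsilyloxy)-3α-(triethylsilyloxy)-7βH,10βH-eremophil-11-en-8-one | C=C(C)[C@@H]1C[C@@]2(C)[C@H](CC[C@@H](O[Si](CC)(CC)CC)[C@@H]2C)[C@@H](O[Si](C)(C)C(C)(C)C)C1=O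
F8 | step 13 | 9β-(tert-butyldimethylsilyloxy)-3α-(triethylsilyloxy)-7αH,10βH-eremophil-11-en-8-one | C=C(C)[C@H]1C[C@@]2(C)[C@H](CC[C@@H](O[Si](CC)(CC)CC)[C@@H]2C)[C@@H](O[Si](C)(C)C(C)(C)C)C1=O
F9 | step 11 | 9β-(N-phenylaminooxy)-3α-(triethylsilyloxy)-7βH,10βH-eremophil-11-en-8-one | C=C(C)[C@@H]1C[C@@]2(C)[C@H](CC[C@@H](O[Si](CC)(CC)CC)[C@@H]2C)[C@@H](ONc3ccccc3)C1=O
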